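The complex with two exchanged comes late: in gamma at 3.00 h it reads 2% against 20% of complex with one exchanged, so I watch what feeds it.

| setting | gamma | alpha | beta | flask |
|---|---|---|---|---|
| starting complex | 0.14 M | 0.21 M | 0.28 M | 0.28 M |
| incoming ligand | 0.84 M | 0.84 M | 0.42 M | 0.840 M |
| remark | run made earlier | run made earlier | run made earlier |  |
| time |  |  |  | 20 h |

- gamma (time / h: complex with two exchanged / %, complex with one exchanged / %, starting complex / %): 3.00: 2, 20, 62; 6.00: 8, 23, 43; 10.0: 10, 19, 24; 12.0: 11, 15, 19; 15.0: 9, 9, 17; 20.0: 11, 6, 7
- alpha (time / h: complex with two exchanged / %, complex with one exchanged / %, starting complex / %): 3.00: 3, 18, 61; 6.00: 7, 24, 40; 10.0: 9, 16, 23; 12.0: 8, 16, 20; 15.0: 10, 11, 15; 20.0: 11, 9, 11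
- beta (time / h: complex with two exchanged / %, complex with one exchanged / %, starting complex / %): 4.00: 0, 16, 60; 8.00: 3, 15, 42; 12.0: 4, 18, 34; 15.0: 8, 16, 26; 20.0: 9, 14, 21

(standard deviation of a reading: 1.5 percentage points)



- equivalents of incoming ligand to starting complex, everything else as given, that leave most complex with two exchanged at 20 h
- the amount of complex with two exchanged then, in percent of the starting complex charged
- the amount of complex with two exchanged with the amounts as given

The starting complex is the limiting reagent of the flask, charged at 0.28 M against 0.840 M of incoming ligand, so I write its balance in fractions of the charge. In alpha at 20.0 h the three read species hold 31.0%, and the rest sits in forms I don't read.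

I need two times: the asked 20 h, and the life of the starting complex, the time in which its remaining fraction falls by the factor e. Gamma and alpha share the flask's ligand charge, and their last readings together give a life of 8.22 h. The flask therefore runs 2.43 lives, which by my estimate leaves 8.77% of its starting complex. Gamma and alpha both read 11% of complex with two exchanged at 20.0 h, so I commit to about that for the flask. Beta, charged like the flask in starting complex but with half the ligand, reads a longer life of 12.8 h and 9% of complex with two exchanged at 20.0 h.

The forecast says 10.5%, between 8.5% and 12.5%, and a best of 11.2% at 3.5 equiv: “The optimum is broad”.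

The flask gives 10.5%, and 10.8% at 3.70 equiv, inside the forecast's ranges. Left until 200 h, it still holds 11.4% of complex with two exchanged. Its starting complex stands at 9.88% after 20.0 h, against my 8.77%.

    starting complex + incoming ligand ⇌ leaving ligand + complex with one exchanged (K = 2.60, k = 0.160 L mol⁻¹ h⁻¹)
    complex with one exchanged + incoming ligand ⇌ leaving ligand + complex with two exchanged (K = 12.0, k = 0.130 L mol⁻¹ h⁻¹)
    complex with two exchanged + incoming ligand ⇌ leaving ligand + complex with three exchanged (K = 0.920, k = 0.240 L mol⁻¹ h⁻¹)
    2 starting complex → homo dimer (k = 0.160 L mol⁻¹ h⁻¹)
    complex with one exchanged + incoming ligand → over-reaction product (k = 0.190 L mol⁻¹ h⁻¹)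

For the neighbour charged with 0.70 M of starting complex at the same ligand charge, 8.22 h again gives 8.77%. After 20.0 h that neighbour holds 9.8% of starting complex and 8.81% of complex with two exchanged.

The runs were generated by integration for substances that don't exist; scatter was added.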